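**Plan**

- Retrosynthesis: the benzyl ethers, two temporary C2 ester groups and the C1 oxidation level are adjusted last. The cyclohexanone ring is then cut at C1–C2 and C4–C4a into 2,3-bis(benzyloxy)benzaldehyde (C1, C8a, C4a) and a racemic naphthyl cyclopropane-1,1-diester (C2–C3–C4).
- Enabling feature: C4 carries the 4-oxygenated 8-methoxynaphthalen-1-yl ring, a donor that makes the C4 benzylic cation easily and reversibly available. C4a is para to O7 and is the only free position ortho to C8a on the benzene ring. A gem-diester parked on C2 makes C2 nucleophilic.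
- Forward: 1,5-dimethoxynaphthalene is formylated, its para oxygen is changed from methyl to benzyl, and Knoevenagel/Corey–Chaykovsky reactions give the cyclopropane. In the key step an oxolane forms first (C1–C2 plus a transient C4–O bond) and is switched in the same flask to the carbocycle (C4–C4a).
- Stereochemistry: a chiral Mg(II)–pybox catalyst sets C1 in a dynamic kinetic asymmetric cycloaddition. C1 passes its configuration to C4 (cis) in the ring closure and is then oxidized away, leaving (S)-C4.
- End game: oxidation at C1, double dealkoxycarbonylation at C2, hydrogenolysis of three benzyl ethers.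

Key step: step 7

Assumption: the ring closure in step 7 is taken to be cis-selective (C1–O pseudoaxial, naphthyl pseudoequatorial); if it proved trans-selective, the ligand antipode would be used and only the descriptors of 10 and 11 would change.

**Route**

Step 1
Reactants: 1 1,5-dimethoxynaphthalene
Product: 2 4,8-dimethoxynaphthalene-1-carbaldehyde
Conditions: POCl3, DMF, 0 → 90 °C; then H2O
Reagents that add atoms: N,N-dimethylformamide CN(C)C=O; water O
Why: Vilsmeier–Haack formylation of the C2-symmetric diether should occur para to a methoxy group, so a single aldehyde with the second methoxy group peri to the formyl group is expected.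

Step 2
Reactants: 2 4,8-dimethoxynaphthalene-1-carbaldehyde
Product: 3 4-hydroxy-8-methoxynaphthalene-1-carbaldehyde
Conditions: EtSNa, DMF, 100 °C; then 1 M HCl
Reagents that add atoms: none
Why: Thiolate SN2 demethylation should select the 4-methoxy group, whose aryloxide is conjugated (para) to the formyl group, while the peri 8-methoxy group is not conjugated to C1 and should stay.

Step 3
Reactants: 3 4-hydroxy-8-methoxynaphthalene-1-carbaldehyde
Product: 4 4-(benzyloxy)-8-methoxynaphthalene-1-carbaldehyde
Conditions: BnBr, K2CO3, DMF, rt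
Reagents that add atoms: benzyl bromide BrCc1ccccc1
Why: Williamson etherification of the acidic naphthol marks the oxygen that must be free in the target with a group removable beside the methyl ether.

Step 4
Reactants: 4 4-(benzyloxy)-8-methoxynaphthalene-1-carbaldehyde; 5 dimethyl malonate
Product: 6 dimethyl 2-{[4-(benzyloxy)-8-methoxynaphthalen-1-yl]methylidene}propanedioate
Conditions: piperidine (cat.), AcOH (cat.), toluene, reflux, Dean–Stark
Reagents that add atoms: none
Why: Knoevenagel condensation driven by azeotropic removal of water installs C2 with its two temporary ester groups.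

Step 5
Reactants: 6 dimethyl 2-{[4-(benzyloxy)-8-methoxynaphthalen-1-yl]methylidene}propanedioate
Product: 7 dimethyl 2-[4-(benzyloxy)-8-methoxynaphthalen-1-yl]cyclopropane-1,1-dicarboxylate (racemic)
Conditions: Me3S(O)I, NaH, DMF, 0 °C → rt
Reagents that add atoms: trimethylsulfoxonium iodide C[S+](C)(C)=O.[I-]
Why: Corey–Chaykovsky cyclopropanation (conjugate addition of the sulfoxonium methylide, then 3-exo-tet closure) supplies C3; the racemate is what the dynamic key step requires.

Step 6
Reactants: 8 2,3-dihydroxybenzaldehyde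
Product: 9 2,3-bis(benzyloxy)benzaldehyde
Conditions: BnBr, K2CO3, DMF, 60 °C
Reagents that add atoms: benzyl bromide BrCc1ccccc1
Why: Double Williamson etherification protects the catechol and leaves the position para to O3 as the only free ortho site next to the formyl-bearing carbon.

Step 7
Reactants: 7 dimethyl 2-[4-(benzyloxy)-8-methoxynaphthalen-1-yl]cyclopropane-1,1-dicarboxylate (racemic); 9 2,3-bis(benzyloxy)benzaldehyde
Product: 11 dimethyl (1R,4S)-7,8-bis(benzyloxy)-4-[4-(benzyloxy)-8-methoxynaphthalen-1-yl]-1-hydroxy-3,4-dihydronaphthalene-2,2(1H)-dicarboxylate, via cis-oxolane cycloadduct 10 (not isolated)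
Conditions: MgI2 (10 mol %), 4-Cl-tBu-pybox (12 mol %, the antipode that delivers the (2R,5R) adduct), CCl4, rt; then CH2Cl2, BF3·OEt2 (30 mol %), −40 → 0 °C, one pot
Reagents that add atoms: none
Why: Proposed new method: the Mg(II)–pybox Lewis acid chelates the gem-diester of 7, whose bond from C(CO2Me)2 to the naphthyl-bearing carbon ionizes reversibly because the 4-benzyloxy-8-methoxynaphthalen-1-yl donor stabilizes the benzylic cation, so the enantiomers of 7 interconvert while the faster-reacting one undergoes SN2-like attack by the aldehyde oxygen of 9 and the magnesium malonate then adds to the resulting oxocarbenium carbon (C1–C2 bond) to give the cis-oxolane 10. BF3·OEt2 then re-ionizes the naphthyl-substituted C–O bond of 10 and the cation is trapped by the aldehyde-derived benzene ring (C4–C4a bond), an isomerization driven by the exchange of a C–O for a C–C bond. The closest known reaction types are the Lewis-acid (3+2) annulation of donor–acceptor cyclopropanes with aldehydes, including its dynamic kinetic asymmetric Mg–pybox variant, and the acid-induced rearrangement of 2,5-diaryltetrahydrofurans to aryltetralins; what is untested is their union in one flask on a 3,3-diester oxolane. The oxolane closes by aldol-type attack on the O-alkylated aldehyde (formally 5-endo-trig), and the carbocycle by a six-membered Friedel–Crafts closure in which the aromatic C4a–C8a bond lies inside the new ring (6-endo). C1 is set by the ligand in the cycloaddition, and C4 is set by C1 in the ring closure: the C1–O bond stands pseudoaxial to avoid the peri 8-benzyloxy group and the naphthyl group takes the pseudoequatorial site away from the axial C2 ester, which is the cis (1R,4S) arrangement. The step needs site-selective ionization (secured by the para-oxygenated naphthyl donor at C5 of 10, against a C2 flanked by the electron-poor gem-diester) and regioselective arylation (C6 of the aldehyde ring is the only free ortho position and is para to the 3-benzyloxy group).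

Step 8
Reactants: 11 dimethyl (1R,4S)-7,8-bis(benzyloxy)-4-[4-(benzyloxy)-8-methoxynaphthalen-1-yl]-1-hydroxy-3,4-dihydronaphthalene-2,2(1H)-dicarboxylate
Product: 12 dimethyl (4S)-7,8-bis(benzyloxy)-4-[4-(benzyloxy)-8-methoxynaphthalen-1-yl]-1-oxo-3,4-dihydronaphthalene-2,2(1H)-dicarboxylate
Conditions: Dess–Martin periodinane, CH2Cl2, 0 °C → rt
Reagents that add atoms: none
Why: Dess–Martin oxidation of the benzylic secondary alcohol gives the ketone and removes the relay stereocentre C1; C2 is quaternary and C4 is not touched, so nothing can epimerize.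

Step 9
Reactants: 12 dimethyl (4S)-7,8-bis(benzyloxy)-4-[4-(benzyloxy)-8-methoxynaphthalen-1-yl]-1-oxo-3,4-dihydronaphthalene-2,2(1H)-dicarboxylate
Product: 14 (4S)-7,8-bis(benzyloxy)-4-[4-(benzyloxy)-8-methoxynaphthalen-1-yl]-3,4-dihydronaphthalen-1(2H)-one, via β-keto monoester 13 (not isolated)
Conditions: LiCl, H2O, DMSO, 150 °C
Reagents that add atoms: none
Why: Krapcho dealkoxycarbonylation should run twice, chloride demethylating an ester of the 2-acylmalonate with loss of CO2 to a ketone-stabilized enolate and the β-keto ester 13 repeating the sequence, so both helper esters leave C2.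

Step 10
Reactants: 14 (4S)-7,8-bis(benzyloxy)-4-[4-(benzyloxy)-8-methoxynaphthalen-1-yl]-3,4-dihydronaphthalen-1(2H)-one
Product: 15 (4S)-7,8-dihydroxy-4-(4-hydroxy-8-methoxynaphthalen-1-yl)-3,4-dihydronaphthalen-1(2H)-one
Conditions: H2 (1 atm), 10% Pd/C, EtOAc–MeOH, rt
Reagents that add atoms: none
Why: Hydrogenolysis should cleave the three aryl benzyl ethers under conditions that leave the aryl methyl ether, the ketone (hydrogen-bonded to the new 8-OH) and the C4 stereocentre intact.

**Compound list**

1 | 1,5-dimethoxynaphthalene | COc1cccc2c(OC)cccc12 | starting material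
2 | 4,8-dimethoxynaphthalene-1-carbaldehyde | COc1cccc2c(OC)ccc(C=O)c12 | intermediate
3 | 4-hydroxy-8-methoxynaphthalene-1-carbaldehyde | COc1cccc2c(O)ccc(C=O)c12 | intermediate
4 | 4-(benzyloxy)-8-methoxynaphthalene-1-carbaldehyde | COc1cccc2c(OCc3ccccc3)ccc(C=O)c12 | intermediate
5 | dimethyl malonate | COC(=O)CC(=O)OC | starting material
6 | dimethyl 2-{[4-(benzyloxy)-8-methoxynaphthalen-1-yl]methylidene}propanedioate | COc1cccc2c(OCc3ccccc3)ccc(C=C(C(=O)OC)C(=O)OC)c12 | intermediate
7 | dimethyl 2-[4-(benzyloxy)-8-methoxynaphthalen-1-yl]cyclopropane-1,1-dicarboxylate (racemic) | COc1cccc2c(OCc3ccccc3)ccc(C3CC3(C(=O)OC)C(=O)OC)c12 | intermediate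
8 | 2,3-dihydroxybenzaldehyde | O=Cc1cccc(O)c1O | starting material
9 | 2,3-bis(benzyloxy)benzaldehyde | O=Cc1cccc(OCc2ccccc2)c1OCc1ccccc1 | intermediate
10 | dimethyl (2R,5R)-5-[4-(benzyloxy)-8-methoxynaphthalen-1-yl]-2-[2,3-bis(benzyloxy)phenyl]oxolane-3,3-dicarboxylate | O1[C@H](c2cccc(OCc5ccccc5)c2OCc5ccccc5)C(C(=O)OC)(C(=O)OC)C[C@@H]1c1ccc(OCc5ccccc5)c2cccc(OC)c12 | intermediate (not isolated)
11 | dimethyl (1R,4S)-7,8-bis(benzyloxy)-4-[4-(benzyloxy)-8-methoxynaphthalen-1-yl]-1-hydroxy-3,4-dihydronaphthalene-2,2(1H)-dicarboxylate | COc1cccc2c(OCc5ccccc5)ccc([C@@H]3CC(C(=O)OC)(C(=O)OC)[C@H](O)c4c3ccc(OCc5ccccc5)c4OCc5ccccc5)c12 | intermediate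
12 | dimethyl (4S)-7,8-bis(benzyloxy)-4-[4-(benzyloxy)-8-methoxynaphthalen-1-yl]-1-oxo-3,4-dihydronaphthalene-2,2(1H)-dicarboxylate | COc1cccc2c(OCc5ccccc5)ccc([C@@H]3CC(C(=O)OC)(C(=O)OC)C(=O)c4c3ccc(OCc5ccccc5)c4OCc5ccccc5)c12 | intermediate
13 | methyl (4S)-7,8-bis(benzyloxy)-4-[4-(benzyloxy)-8-methoxynaphthalen-1-yl]-1-oxo-1,2,3,4-tetrahydronaphthalene-2-carboxylate (C2 epimers) | COc1cccc2c(OCc5ccccc5)ccc([C@@H]3CC(C(=O)OC)C(=O)c4c3ccc(OCc5ccccc5)c4OCc5ccccc5)c12 | intermediate (not isolated)
14 | (4S)-7,8-bis(benzyloxy)-4-[4-(benzyloxy)-8-methoxynaphthalen-1-yl]-3,4-dihydronaphthalen-1(2H)-one | COc1cccc2c(OCc5ccccc5)ccc([C@@H]3CCC(=O)c4c3ccc(OCc5ccccc5)c4OCc5ccccc5)c12 | intermediate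
15 | (4S)-7,8-dihydroxy-4-(4-hydroxy-8-methoxynaphthalen-1-yl)-3,4-dihydronaphthalen-1(2H)-one | COc1cccc2c(O)ccc([C@@H]3CCC(=O)c4c3ccc(O)c4O)c12 | target

**Count and risks**

Total steps: 10. Longest linear sequence: 9 (steps 1–5, 7–10).

Steps most likely to fail:

Step 7. The chiral catalyst may discriminate poorly with the peri-substituted naphthyl donor, the C1 configuration may leak through retro-aldol reversal before ring closure, or the cis relay from C1 to C4 may be incomplete. The fallback uses known chemistry, sets out from 4 and returns at 14. Commercial 1-(2,3-dihydroxyphenyl)ethan-1-one is benzylated (BnBr, K2CO3) to 1-[2,3-bis(benzyloxy)phenyl]ethan-1-one F1. Claisen–Schmidt condensation of F1 with 4 (NaOH, EtOH) should give (E)-1-[2,3-bis(benzyloxy)phenyl]-3-[4-(benzyloxy)-8-methoxynaphthalen-1-yl]prop-2-en-1-one F2. Corey–Chaykovsky cyclopropanation (Me3S(O)I, NaH, DMSO) should give racemic trans-[2,3-bis(benzyloxy)phenyl]{2-[4-(benzyloxy)-8-methoxynaphthalen-1-yl]cyclopropyl}methanone F3. SnCl4 in CH2Cl2 should open the cyclopropane at the naphthyl-bearing carbon and close the cation para to the 3-benzyloxy group (cationic homo-Nazarov-type cyclization of aryl 2-arylcyclopropyl ketones to 4-aryl-1-tetralones), giving racemic 7,8-bis(benzyloxy)-4-[4-(benzyloxy)-8-methoxynaphthalen-1-yl]-3,4-dihydronaphthalen-1(2H)-one F4. Preparative chromatography on a chiral stationary phase then separates 14 from its (4R)-enantiomer F5.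

Step 9. The non-enolizable β-keto diester may open by retro-Claisen cleavage at 150 °C, chloride may remove the benzyl group ortho to the ketone, or the basic lithium salts may erode the C4 configuration. The fallback changes the helper esters so that they leave at room temperature; it sets out from 4 and returns at 14. Knoevenagel condensation of 4 with di(prop-2-en-1-yl) propanedioate should give di(prop-2-en-1-yl) 2-{[4-(benzyloxy)-8-methoxynaphthalen-1-yl]methylidene}propanedioate F6. Corey–Chaykovsky reaction should give the racemic diallyl cyclopropane-1,1-dicarboxylate F7. The conditions of step 7 with 9 should give, through the diallyl (2R,5R)-oxolane F8, the diallyl (1R,4S)-1-hydroxy-tetralin-2,2-dicarboxylate F9. Dess–Martin oxidation should give the diallyl (4S)-1-oxo-2,2-dicarboxylate F10. Palladium-catalysed deallylation–decarboxylation (Pd(OAc)2, PPh3, HCO2H–Et3N, THF, rt; Tsuji–Trost type) of F10 should then give 14.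

Step 5. Conjugate addition of the sulfoxonium ylide to the hindered, donor-deactivated alkylidene malonate may be slow and reversible, with retro-Knoevenagel cleavage competing. The fallback sets out from 4 and returns at 7. Wittig methylenation (Ph3P=CH2, THF) should give 1-(benzyloxy)-4-ethenyl-5-methoxynaphthalene F11. Rh2(esp)2-catalysed cyclopropanation of F11 with dimethyl diazomalonate (CH2Cl2, rt) should give 7 without passing through 6.

**Further compounds**

F1 | step 7 | 1-[2,3-bis(benzyloxy)phenyl]ethan-1-one | CC(=O)c1cccc(OCc2ccccc2)c1OCc1ccccc1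
F2 | step 7 | (E)-1-[2,3-bis(benzyloxy)phenyl]-3-[4-(benzyloxy)-8-methoxynaphthalen-1-yl]prop-2-en-1-one | COc1cccc2c(OCc3ccccc3)ccc(/C=C/C(=O)c3cccc(OCc4ccccc4)c3OCc3ccccc3)c12
F3 | step 7 | trans-[2,3-bis(benzyloxy)phenyl]{2-[4-(benzyloxy)-8-methoxynaphthalen-1-yl]cyclopropyl}methanone (racemic, one enantiomer drawn) | COc1cccc2c(OCc3ccccc3)ccc([C@H]3C[C@@H]3C(=O)c3cccc(OCc4ccccc4)c3OCc3ccccc3)c12
F4 | step 7 | 7,8-bis(benzyloxy)-4-[4-(benzyloxy)-8-methoxynaphthalen-1-yl]-3,4-dihydronaphthalen-1(2H)-one (racemic) | COc1cccc2c(OCc5ccccc5)ccc(C3CCC(=O)c4c3ccc(OCc5ccccc5)c4OCc5ccccc5)c12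
F5 | step 7 | (4R)-7,8-bis(benzyloxy)-4-[4-(benzyloxy)-8-methoxynaphthalen-1-yl]-3,4-dihydronaphthalen-1(2H)-one | COc1cccc2c(OCc5ccccc5)ccc([C@H]3CCC(=O)c4c3ccc(OCc5ccccc5)c4OCc5ccccc5)c12
F6 | step 9 | di(prop-2-en-1-yl) 2-{[4-(benzyloxy)-8-methoxynaphthalen-1-yl]methylidene}propanedioate | COc1cccc2c(OCc3ccccc3)ccc(C=C(C(=O)OCC=C)C(=O)OCC=C)c12
F7 | step 9 | di(prop-2-en-1-yl) 2-[4-(benzyloxy)-8-methoxynaphthalen-1-yl]cyclopropane-1,1-dicarboxylate (racemic) | COc1cccc2c(OCc3ccccc3)ccc(C3CC3(C(=O)OCC=C)C(=O)OCC=C)c12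
F8 | step 9 | di(prop-2-en-1-yl) (2R,5R)-5-[4-(benzyloxy)-8-methoxynaphthalen-1-yl]-2-[2,3-bis(benzyloxy)phenyl]oxolane-3,3-dicarboxylate | O1[C@H](c2cccc(OCc5ccccc5)c2OCc5ccccc5)C(C(=O)OCC=C)(C(=O)OCC=C)C[C@@H]1c1ccc(OCc5ccccc5)c2cccc(OC)c12
F9 | step 9 | di(prop-2-en-1-yl) (1R,4S)-7,8-bis(benzyloxy)-4-[4-(benzyloxy)-8-methoxynaphthalen-1-yl]-1-hydroxy-3,4-dihydronaphthalene-2,2(1H)-dicarboxylate | COc1cccc2c(OCc5ccccc5)ccc([C@@H]3CC(C(=O)OCC=C)(C(=O)OCC=C)[C@H](O)c4c3ccc(OCc5ccccc5)c4OCc5ccccc5)c12
F10 | step 9 | di(prop-2-en-1-yl) (4S)-7,8-bis(benzyloxy)-4-[4-(benzyloxy)-8-methoxynaphthalen-1-yl]-1-oxo-3,4-dihydronaphthalene-2,2(1H)-dicarboxylate | COc1cccc2c(OCc5ccccc5)ccc([C@@H]3CC(C(=O)OCC=C)(C(=O)OCC=C)C(=O)c4c3ccc(OCc5ccccc5)c4OCc5ccccc5)c12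
F11 | step 5 | 1-(benzyloxy)-4-ethenyl-5-methoxynaphthalene | COc1cccc2c(OCc3ccccc3)ccc(C=C)c12
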